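**Retrosynthetic overview**
1. Feature: ring A is a phloroglucinol ring. In a 3,5-dioxygenated phenoxy group attached through O1, the two carbons ortho to the ether oxygen (future C4a and C8) are equivalent. Ring C can therefore be closed last at C4–C4a without a regiochemical question, with ring B already on the future C3.
2. Target ⇒ (global hydrogenolysis) tetrabenzyl ether ⇒ (C4–C4a, Friedel–Crafts cycloacylation) (Z)-3-aryloxy-2-arylacrylic acid.
3. O1–C2 ⇒ vinylic substitution of a β-chloroacrylate by 3,5-bis(benzyloxy)phenoxide. C3 and C4 ⇒ ethyl diazoacetate, inserted into the ring B aldehyde with 1,2-aryl shift, so that the formyl carbon becomes C2.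
4. Ring D ⇒ propargyl Claisen chromene annulation on 5-hydroxyvanillin, Jacobsen–Katsuki epoxidation (sets the S carbinol centre), and hydride opening at the benzylic carbon.
5. Ring order: B (bought) → D → A (brought in as the phenol) → C.

Key step: step 12

Assumption: the facial preference established for 2,2-dimethyl-2H-chromenes with the (S,S)-configured salen manganese chloride complex, giving the (3S,4S)-epoxide, is taken to hold for the 5-formyl chromene used here; the acrylates of steps 8 to 11 are drawn as Z isomers, and any E isomer would be carried along because step 12 equilibrates the alkene.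

**Step 1**
Reactants: 1 5-hydroxyvanillin (3,4-dihydroxy-5-methoxybenzaldehyde)
Product: 2 4-(benzyloxy)-3-hydroxy-5-methoxybenzaldehyde
Conditions: BnBr (1.0 equiv), Li2CO3, DMF, 50 °C
Reagents that add atoms: benzyl bromide, BrCc1ccccc1
Why: Williamson etherification under weak-base control, in which only the 4-OH (para to the formyl group and clearly the more acidic phenol) is ionised, so alkylation should stop at the 4-O-monoether and leave the 3-OH free.

**Step 2**
Reactants: 2 4-(benzyloxy)-3-hydroxy-5-methoxybenzaldehyde; 3 3-chloro-3-methylbut-1-yne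
Product: 4 4-(benzyloxy)-3-methoxy-5-[(2-methylbut-3-yn-2-yl)oxy]benzaldehyde
Conditions: DBU, CuCl2·2H2O (cat.), MeCN, 0 °C
Reagents that add atoms: none
Why: Copper-catalysed propargylic etherification of a phenol with a tertiary propargylic chloride, a method that works well for acceptor-substituted phenols and leaves the aldehyde and the benzyl ether alone.

**Step 3**
Reactants: 4 4-(benzyloxy)-3-methoxy-5-[(2-methylbut-3-yn-2-yl)oxy]benzaldehyde
Product: 5 8-(benzyloxy)-7-methoxy-2,2-dimethyl-2H-chromene-5-carbaldehyde
Conditions: PhNEt2, 190 °C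
Reagents that add atoms: none
Why: Aromatic propargyl Claisen rearrangement followed by 1,5-hydrogen shift and oxa-6π electrocyclisation, which can only go to the carbon between the ether oxygen and the formyl group because the other ortho position carries the benzyloxy group, so ring D forms with one regiochemistry.

**Step 4**
Reactants: 5 8-(benzyloxy)-7-methoxy-2,2-dimethyl-2H-chromene-5-carbaldehyde
Product: 6 (3S,4S)-8-(benzyloxy)-3,4-epoxy-7-methoxy-2,2-dimethylchroman-5-carbaldehyde
Conditions: (S,S)-N,N'-bis(3,5-di-tert-butylsalicylidene)-1,2-cyclohexanediaminomanganese chloride (cat.), 4-phenylpyridine N-oxide (cat.), aq. NaOCl (pH 11.3), CH2Cl2, 0 °C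
Reagents that add atoms: sodium hypochlorite, [Na+].[O-]Cl
Why: Jacobsen–Katsuki epoxidation, for which 2,2-dimethylchromenes are a privileged cis-alkene class; the chiral salen ligand controls the face and sets C3 as S, while the non-enolisable aldehyde stays in the organic phase and, as an acceptor ortho to C4a, tempers the lability of the benzylic epoxide.

**Step 5**
Reactants: 6 (3S,4S)-8-(benzyloxy)-3,4-epoxy-7-methoxy-2,2-dimethylchroman-5-carbaldehyde
Product: 7 (3S)-8-(benzyloxy)-5-(hydroxymethyl)-7-methoxy-2,2-dimethylchroman-3-ol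
Conditions: LiAlH4, THF, 0 °C → rt (epoxide added to the hydride); aqueous work-up
Reagents that add atoms: none
Why: SN2 hydride opening of the epoxide at the benzylic C4 in the trans-diaxial (Fürst–Plattner) sense, C3 being shielded by the neighbouring gem-dimethyl carbon; the C3–O bond is untouched so the S centre is retained, the aldehyde is reduced at the same time, and the short peri CH2O arm cannot reach the axial trajectory needed to open the epoxide itself.

**Step 6**
Reactants: 7 (3S)-8-(benzyloxy)-5-(hydroxymethyl)-7-methoxy-2,2-dimethylchroman-3-ol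
Product: 8 (3S)-8-(benzyloxy)-3-hydroxy-7-methoxy-2,2-dimethylchroman-5-carbaldehyde
Conditions: MnO2, CH2Cl2, rt
Reagents that add atoms: none
Why: Chemoselective MnO2 oxidation of a benzylic primary alcohol, which leaves the saturated, hindered secondary alcohol and its stereocentre unchanged.

**Step 7**
Reactants: 8 (3S)-8-(benzyloxy)-3-hydroxy-7-methoxy-2,2-dimethylchroman-5-carbaldehyde
Product: 9 (3S)-3,8-bis(benzyloxy)-7-methoxy-2,2-dimethylchroman-5-carbaldehyde
Conditions: BnOC(=NH)CCl3, TfOH (cat.), CH2Cl2/cyclohexane, 0 °C → rt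
Reagents that add atoms: benzyl 2,2,2-trichloroacetimidate, ClC(Cl)(Cl)C(=N)OCc1ccccc1
Why: Acid-catalysed trichloroacetimidate O-benzylation, chosen over alkoxide conditions so that no alkoxide meets the aldehyde; the C3–O bond is not broken, so the configuration is kept.

**Step 8**
Reactants: 9 (3S)-3,8-bis(benzyloxy)-7-methoxy-2,2-dimethylchroman-5-carbaldehyde; 10 ethyl diazoacetate
Product: 11 ethyl (Z)-2-[(3S)-3,8-bis(benzyloxy)-7-methoxy-2,2-dimethylchroman-5-yl]-3-hydroxyacrylate (enol form of the α-formyl ester)
Conditions: HBF4·OEt2 (10 mol %), CH2Cl2, −78 °C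
Reagents that add atoms: none
Why: Acid-catalysed addition of the diazo carbon to the activated formyl group and loss of N2 with 1,2-aryl shift (the aryl-migration branch of the Büchner–Curtius–Schlotterbeck/Roskamp manifold, known for electron-rich benzaldehydes); the para-benzyloxy group raises the migratory aptitude of ring B over hydride, so the hindered C3–C1' bond arises by migration and the product should rest as the hydrogen-bonded Z enol.

**Step 9**
Reactants: 11 ethyl (Z)-2-[(3S)-3,8-bis(benzyloxy)-7-methoxy-2,2-dimethylchroman-5-yl]-3-hydroxyacrylate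
Product: 12 ethyl (Z)-2-[(3S)-3,8-bis(benzyloxy)-7-methoxy-2,2-dimethylchroman-5-yl]-3-chloroacrylate
Conditions: (chloromethylene)dimethyliminium chloride, CH2Cl2, 0 °C → rt
Reagents that add atoms: (chloromethylene)dimethyliminium chloride, C[N+](C)=CCl.[Cl-]
Why: Vilsmeier-type deoxychlorination of a β-dicarbonyl enol, in which O-activation turns the enol oxygen into a leaving group that chloride displaces by addition–elimination; the halide is preferred to an enol sulfonate because a phenoxide can strip a sulfonyl group by attack at sulfur but can attack a β-chloroacrylate only at carbon.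

**Step 10**
Reactants: 12 ethyl (Z)-2-[(3S)-3,8-bis(benzyloxy)-7-methoxy-2,2-dimethylchroman-5-yl]-3-chloroacrylate; 13 3,5-bis(benzyloxy)phenol
Product: 14 ethyl (Z)-3-[3,5-bis(benzyloxy)phenoxy]-2-[(3S)-3,8-bis(benzyloxy)-7-methoxy-2,2-dimethylchroman-5-yl]acrylate
Conditions: Cs2CO3, DMF, rt → 50 °C
Reagents that add atoms: none
Why: Nucleophilic vinylic substitution (addition–elimination), the opening move of the Ruhemann chromone synthesis from β-chloro-α,β-unsaturated esters and phenoxides; the caesium phenoxide in DMF should react at oxygen rather than at ring carbon, the α-aryl ester stabilises the carbanion, and chloride loss is expected with predominant retention.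

**Step 11**
Reactants: 14 ethyl (Z)-3-[3,5-bis(benzyloxy)phenoxy]-2-[(3S)-3,8-bis(benzyloxy)-7-methoxy-2,2-dimethylchroman-5-yl]acrylate
Product: 15 (Z)-3-[3,5-bis(benzyloxy)phenoxy]-2-[(3S)-3,8-bis(benzyloxy)-7-methoxy-2,2-dimethylchroman-5-yl]acrylic acid
Conditions: LiOH, THF/MeOH/H2O, 40 °C; then 1 M HCl to pH 3
Reagents that add atoms: lithium hydroxide, [Li+].[OH-]
Why: Ester saponification (BAc2) as in the classical aryloxyacrylate series; donation from the ether oxygen lowers the electrophilicity of the β-carbon, so hydroxide should attack the ester carbonyl rather than displace the phenoxide, and benzyl ethers are inert to base.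

**Step 12**
Reactants: 15 (Z)-3-[3,5-bis(benzyloxy)phenoxy]-2-[(3S)-3,8-bis(benzyloxy)-7-methoxy-2,2-dimethylchroman-5-yl]acrylic acid
Product: 17 tetra-O-benzyl ether of the target (5,7-bis(benzyloxy)-3-[(3S)-3,8-bis(benzyloxy)-7-methoxy-2,2-dimethylchroman-5-yl]-4H-chromen-4-one), via mixed trifluoroacetic anhydride 16 (not isolated)
Conditions: (CF3CO)2O (excess), CH2Cl2, 0 °C → rt (15 added to the cold anhydride)
Reagents that add atoms: none
Why: Trifluoroacetic anhydride converts acid 15 into the acyl trifluoroacetate 16, which, as such or after ionisation to the oxygen-stabilised vinylogous acylium ion, is attacked by the ring A carbon ortho to the vinyl ether oxygen, and proton loss from the arenium ion restores aromaticity and leaves the C4–C4a bond. The closest known reaction type is the Ruhemann-type chromone and flavone synthesis by Friedel–Crafts cycloacylation of β-aryloxyacrylic acids, together with the anhydride-mediated closure of aryloxy acids on phloroglucinol-type rings to chromanones and xanthones. Ring C closes in a 6-exo-trig mode at the anhydride carbonyl (6-exo-dig if the free acylium ion reacts), all six ring atoms being sp2 and held in one plane by the Z alkene. No stereocentre is formed, and the S carbinol carbon of ring D, masked as its benzyl ether, is remote from the reacting centres and is not touched. Regioselectivity needs no control because the two carbons ortho to O1 are homotopic and each is also ortho and para to a benzyloxy group, while the geometry is secured by the Z alkene and, for any E isomer, by equilibration through reversible protonation at the α-carbon and through the low Cα–Cβ bond order of the push–pull acylium ion, only the Z form being drained by ring closure. Chemoselectivity over intermolecular trifluoroacetylation of ring A rests on the strain-free intramolecular six-ring transition state, and adding 15 to excess cold anhydride keeps free acid away from the liberated CF3CO2H, so protodecarboxylation should not compete.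

**Step 13**
Reactants: 17 tetra-O-benzyl ether of the target
Product: 18 5,7-dihydroxy-3-[(3S)-3,8-dihydroxy-7-methoxy-2,2-dimethylchroman-5-yl]-4H-chromen-4-one (target)
Conditions: H2 (1 atm), Pd(OH)2/C, THF/MeOH, rt, stopped after uptake of four equivalents of H2
Reagents that add atoms: none
Why: Catalytic hydrogenolysis of three aryl benzyl ethers and one alkyl benzyl ether; the C2=C3 bond is deactivated as a vinylogous ester and shielded by the ortho-substituted ring B, and the methyl ether and the non-benzylic C3–O bond of ring D are inert, so the S centre is kept.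

**Compound list**
1 | 5-hydroxyvanillin | COc1cc(C=O)cc(O)c1O | starting material
2 | 4-(benzyloxy)-3-hydroxy-5-methoxybenzaldehyde | COc1cc(C=O)cc(O)c1OCc1ccccc1 | intermediate
3 | 3-chloro-3-methylbut-1-yne | CC(C)(Cl)C#C | starting material
4 | 4-(benzyloxy)-3-methoxy-5-[(2-methylbut-3-yn-2-yl)oxy]benzaldehyde | COc1cc(C=O)cc(OC(C)(C)C#C)c1OCc1ccccc1 | intermediate
5 | 8-(benzyloxy)-7-methoxy-2,2-dimethyl-2H-chromene-5-carbaldehyde | COc1cc(C=O)c2C=CC(C)(C)Oc2c1OCc1ccccc1 | intermediate
6 | (3S,4S)-8-(benzyloxy)-3,4-epoxy-7-methoxy-2,2-dimethylchroman-5-carbaldehyde | COc1cc(C=O)c2c(c1OCc1ccccc1)OC(C)(C)[C@H]1O[C@H]12 | intermediate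
7 | (3S)-8-(benzyloxy)-5-(hydroxymethyl)-7-methoxy-2,2-dimethylchroman-3-ol | COc1cc(CO)c2c(c1OCc1ccccc1)OC(C)(C)[C@@H](O)C2 | intermediate
8 | (3S)-8-(benzyloxy)-3-hydroxy-7-methoxy-2,2-dimethylchroman-5-carbaldehyde | COc1cc(C=O)c2c(c1OCc1ccccc1)OC(C)(C)[C@@H](O)C2 | intermediate
9 | (3S)-3,8-bis(benzyloxy)-7-methoxy-2,2-dimethylchroman-5-carbaldehyde | COc1cc(C=O)c2c(c1OCc1ccccc1)OC(C)(C)[C@@H](OCc1ccccc1)C2 | intermediate
10 | ethyl diazoacetate | CCOC(=O)C=[N+]=[N-] | starting material
11 | ethyl (Z)-2-[(3S)-3,8-bis(benzyloxy)-7-methoxy-2,2-dimethylchroman-5-yl]-3-hydroxyacrylate | CCOC(=O)/C(=C\O)c1cc(OC)c(OCc2ccccc2)c2OC(C)(C)[C@@H](OCc3ccccc3)Cc12 | intermediate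
12 | ethyl (Z)-2-[(3S)-3,8-bis(benzyloxy)-7-methoxy-2,2-dimethylchroman-5-yl]-3-chloroacrylate | CCOC(=O)/C(=C\Cl)c1cc(OC)c(OCc2ccccc2)c2OC(C)(C)[C@@H](OCc3ccccc3)Cc12 | intermediate
13 | 3,5-bis(benzyloxy)phenol | Oc1cc(OCc2ccccc2)cc(OCc2ccccc2)c1 | starting material
14 | ethyl (Z)-3-[3,5-bis(benzyloxy)phenoxy]-2-[(3S)-3,8-bis(benzyloxy)-7-methoxy-2,2-dimethylchroman-5-yl]acrylate | CCOC(=O)/C(=C\Oc1cc(OCc2ccccc2)cc(OCc2ccccc2)c1)c1cc(OC)c(OCc2ccccc2)c2OC(C)(C)[C@@H](OCc3ccccc3)Cc12 | intermediate
15 | (Z)-3-[3,5-bis(benzyloxy)phenoxy]-2-[(3S)-3,8-bis(benzyloxy)-7-methoxy-2,2-dimethylchroman-5-yl]acrylic acid | OC(=O)/C(=C\Oc1cc(OCc2ccccc2)cc(OCc2ccccc2)c1)c1cc(OC)c(OCc2ccccc2)c2OC(C)(C)[C@@H](OCc3ccccc3)Cc12 | intermediate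
16 | mixed anhydride of 15 with trifluoroacetic acid | FC(F)(F)C(=O)OC(=O)/C(=C\Oc1cc(OCc2ccccc2)cc(OCc2ccccc2)c1)c1cc(OC)c(OCc2ccccc2)c2OC(C)(C)[C@@H](OCc3ccccc3)Cc12 | intermediate
17 | 5,7-bis(benzyloxy)-3-[(3S)-3,8-bis(benzyloxy)-7-methoxy-2,2-dimethylchroman-5-yl]-4H-chromen-4-one | COc1cc(-c2coc3cc(OCc4ccccc4)cc(OCc4ccccc4)c3c2=O)c2c(c1OCc1ccccc1)OC(C)(C)[C@@H](OCc1ccccc1)C2 | intermediate
18 | 5,7-dihydroxy-3-[(3S)-3,8-dihydroxy-7-methoxy-2,2-dimethylchroman-5-yl]-4H-chromen-4-one | COc1cc(-c2coc3cc(O)cc(O)c3c2=O)c2c(c1O)OC(C)(C)[C@@H](O)C2 | target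

**Step count**
- Total step count: 13
- Longest linear sequence: 13 steps (1 → 18)

**Steps most likely to fail**

**Step 12.** The acyl group is a vinylogous carbonate and therefore a weak electrophile, and E to Z equilibration may be slow. Trifluoroacetylation of ring A, acid-induced loss of benzyl ethers or protodecarboxylation could then overtake ring closure.

The fallback reverses the order of events: the C4–C4a bond is made intermolecularly first and C2 is inserted last (the deoxybenzoin approach). It sets out from 11 and 13 and comes back at 17. Hot aqueous-ethanolic KOH deformylates (retro-Claisen) and saponifies 11 to the arylacetic acid F1. In parallel, 13 is benzylated (BnBr, K2CO3, DMF) to 1,3,5-tris(benzyloxy)benzene F2. Friedel–Crafts acylation of F2 by F1 under trifluoroacetic anhydride gives the tris(benzyloxy)deoxybenzoin F3. One equivalent of BCl3 (CH2Cl2, −78 °C), chelated to the ketone, removes one ortho benzyl group and gives the 2-hydroxydeoxybenzoin F4. Heating F4 with DMF dimethyl acetal in toluene adds C2 and closes ring C at O1–C2 to give 17.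

**Step 8.** Hydride migration may compete with aryl migration. Addition to the ortho-substituted, electron-rich aldehyde may also be so slow that the diazoacetate is consumed by the acid.

The fallback replaces the one-step insertion by a classical two-carbon build-up. It sets out from 9 and comes back at 11. Condensation of 9 with methyl (methylthio)methyl sulfoxide (benzyltrimethylammonium hydroxide, THF, reflux) gives the ketene dithioacetal S-oxide F5. HCl in EtOH turns F5 into the ethyl arylacetate F6. Crossed Claisen formylation of F6 with ethyl formate and NaH in THF delivers 11.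

**Step 4.** Facial selectivity may be poor because the peri formyl group at C5 disturbs the side-on approach of the alkene to the salen complex.

The fallback gives up catalyst control in favour of a resolution through covalent diastereomers. It sets out from 8 obtained in insufficient enantiomeric purity and comes back at enantiopure 8. Esterification with (S)-2-methoxy-2-phenylacetic acid (DCC, DMAP, CH2Cl2) gives diastereomeric esters. The (3S)-configured O-methylmandelate ester F7 is separated from these by chromatography or crystallisation. LiOH in aqueous THF then cleaves F7 and returns 8.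

**Further compounds**
F1 | step 12 | 2-[(3S)-3,8-bis(benzyloxy)-7-methoxy-2,2-dimethylchroman-5-yl]acetic acid | OC(=O)Cc1cc(OC)c(OCc2ccccc2)c2OC(C)(C)[C@@H](OCc3ccccc3)Cc12
F2 | step 12 | 1,3,5-tris(benzyloxy)benzene | c1ccc(COc2cc(OCc3ccccc3)cc(OCc3ccccc3)c2)cc1
F3 | step 12 | 2-[(3S)-3,8-bis(benzyloxy)-7-methoxy-2,2-dimethylchroman-5-yl]-1-[2,4,6-tris(benzyloxy)phenyl]ethanone | O=C(Cc1cc(OC)c(OCc2ccccc2)c2OC(C)(C)[C@@H](OCc3ccccc3)Cc12)c1c(OCc2ccccc2)cc(OCc2ccccc2)cc1OCc1ccccc1
F4 | step 12 | 1-[2,4-bis(benzyloxy)-6-hydroxyphenyl]-2-[(3S)-3,8-bis(benzyloxy)-7-methoxy-2,2-dimethylchroman-5-yl]ethanone | O=C(Cc1cc(OC)c(OCc2ccccc2)c2OC(C)(C)[C@@H](OCc3ccccc3)Cc12)c1c(O)cc(OCc2ccccc2)cc1OCc1ccccc1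
F5 | step 8 | (3S)-3,8-bis(benzyloxy)-7-methoxy-2,2-dimethyl-5-[2-(methylsulfinyl)-2-(methylthio)vinyl]chroman (alkene geometry and sulfur configuration not defined) | CSC(=Cc1cc(OC)c(OCc2ccccc2)c2OC(C)(C)[C@@H](OCc3ccccc3)Cc12)S(C)=O
F6 | step 8 | ethyl 2-[(3S)-3,8-bis(benzyloxy)-7-methoxy-2,2-dimethylchroman-5-yl]acetate | CCOC(=O)Cc1cc(OC)c(OCc2ccccc2)c2OC(C)(C)[C@@H](OCc3ccccc3)Cc12
F7 | step 4 | (3S)-8-(benzyloxy)-5-formyl-7-methoxy-2,2-dimethylchroman-3-yl (S)-2-methoxy-2-phenylacetate | COc1cc(C=O)c2c(c1OCc1ccccc1)OC(C)(C)[C@@H](OC(=O)[C@@H](OC)c1ccccc1)C2
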